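With rings lettered A (2,4,6-trihydroxyphenyl end) to G, the plan cuts ring C, whose carbons C1, C3, C4, C5 and C6 all bear oxygen and whose C2 alone bears hydrogen, back to a squarate-derived cyclobutenone. Heating opens the four-membered ring to a dienylketene that closes to the benzene ring by one new C2–C3 bond. The para oxygens arrive differentiated: free OH on C3, silyl ether on C6, the future link to ring D. The precursor is a 4-silyloxy-2,3-dimethoxycyclobutenone carrying on its carbinol carbon a 1-aryloxyvinyl group whose aryl part is the permethylated A–B dimer. A D–E–F–G bromide, made by etherifications and Dakin oxidations, is joined afterwards.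

Key step: step 5

Remarks on the chemistry:
- Ring numbering: in ring C, C1 bears the oxygen to ring B, C2 is CH, C3–C5 bear OH and C6 bears the oxygen to ring D. In ring D, C1 bears the oxygen to ring C, C3 and C4 bear OH and C5 bears the oxygen to ring E.
- The target is achiral. The only stereocentre in the route (the carbinol carbon of 9 and 10) is racemic and is erased in step 5.
- Compounds 1, 4, 7, 16, 17, 21 and 25 are assumed to be catalogue compounds.

Step 1
Reactants: 1 2,4,6-trimethoxybenzaldehyde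
Product: 3 2,4,6-trimethoxyphenol, via 2,4,6-trimethoxyphenyl formate 2 (not isolated)
Conditions: 30% aq. H2O2, cat. H2SO4, MeOH, rt
Reagents that add atoms: hydrogen peroxide, OO
Why: Dakin oxidation (acid-catalysed Baeyer–Villiger variant) in which the aryl group, made electron-rich by two ortho and one para methoxy groups, migrates to oxygen and the formate is methanolysed in the same pot; no stereocentre is formed.

Step 2
Reactants: 4 4-bromo-2,6-dimethoxyphenol
Product: 5 5-bromo-2-(ethenyloxy)-1,3-dimethoxybenzene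
Conditions: vinyl acetate, [Ir(cod)Cl]2 (1 mol%), Na2CO3 (0.6 equiv), toluene, 100 °C
Reagents that add atoms: vinyl acetate, C=COC(C)=O
Why: Iridium-catalysed transfer vinylation of a phenol with vinyl acetate (addition of the monovalent iridium phenoxide to the coordinated alkene, then loss of acetate), which should tolerate the aryl bromide and the two small ortho methoxy groups.

Step 3
Reactants: 3 2,4,6-trimethoxyphenol; 5 5-bromo-2-(ethenyloxy)-1,3-dimethoxybenzene
Product: 6 2-[4-(ethenyloxy)-3,5-dimethoxyphenoxy]-1,3,5-trimethoxybenzene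
Conditions: CuI (10 mol%), picolinic acid (20 mol%), K3PO4, DMSO, 100 °C, Ar
Reagents that add atoms: none
Why: Ullmann-type diaryl ether synthesis with monovalent copper and picolinic acid, a ligand system suited to phenols with two ortho substituents; the bromide carbon has no ortho substituent and the vinyl ether is inert to base.

Step 4
Reactants: 6 2-[4-(ethenyloxy)-3,5-dimethoxyphenoxy]-1,3,5-trimethoxybenzene; 7 dimethyl squarate
Product: 10 rac-4-[(tert-butyldimethylsilyl)oxy]-2,3-dimethoxy-4-{1-[2,6-dimethoxy-4-(2,4,6-trimethoxyphenoxy)phenoxy]ethenyl}cyclobut-2-en-1-one, via 1-aryloxyvinyllithium 8 (not isolated), via lithium alkoxide 9 (not isolated)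
Conditions: t-BuLi (1.0 equiv), THF, −78 °C; cannulate into 7, THF, −78 °C; then TBSOTf, −78 to −30 °C
Reagents that add atoms: tert-butyldimethylsilyl trifluoromethanesulfonate, CC(C)(C)[Si](C)(C)OS(=O)(=O)C(F)(F)F
Why: α-Lithiation of a vinyl ether (both ring positions ortho to the vinyloxy oxygen are blocked by methoxy groups, which also guide the base to the vinylic C–H), 1,2-addition of the vinyllithium to one of the two equivalent squarate carbonyls and O-silylation of the tertiary lithium alkoxide by the silyl triflate; the new quaternary stereocentre forms as a racemate and is erased in step 5.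

Step 5
Reactants: 10 rac-4-[(tert-butyldimethylsilyl)oxy]-2,3-dimethoxy-4-{1-[2,6-dimethoxy-4-(2,4,6-trimethoxyphenoxy)phenoxy]ethenyl}cyclobut-2-en-1-one
Product: 13 4-[(tert-butyldimethylsilyl)oxy]-5-[2,6-dimethoxy-4-(2,4,6-trimethoxyphenoxy)phenoxy]-2,3-dimethoxyphenol, via dienylketene 11 (not isolated), via cyclohexa-2,4-dienone 12 (not isolated)
Conditions: dry degassed toluene, 110 °C
Reagents that add atoms: none
Why: Thermal conrotatory four-electron ring opening of the cyclobutenone cleaves its C1–C4 bond to give dienylketene 11; a disrotatory six-electron electrocyclisation then joins the ketene carbon to the vinyl CH2 (the only C–C bond formed, C2–C3 of ring C) to give cyclohexa-2,4-dienone 12, which enolises to phenol 13. The closest known reaction type is the Moore rearrangement of 4-alkenyl-4-oxycyclobutenones made from squarates, including adducts of α-alkoxyvinyllithiums, to hydroquinone derivatives. Ring C closes in a 6π electrocyclic mode and no stereocentre is created, the racemic carbinol centre of 10 becoming an sp2 carbon. The step needs torquoselectivity: the oxygen donor on the carbinol carbon rotates outward, as established for hydroxy, alkoxy and silyloxy groups in this ring opening, so the aryloxyvinyl group turns inward, next to the ketene. It also needs the ketene to cyclise before it is trapped, which the intramolecular closure in a dry, nucleophile-free solvent should secure. The substitution pattern of ring C (OH on C3 para to the silyl ether on C6, aryloxy on C1, hydrogen on C2) then follows from connectivity alone.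

Step 6
Reactants: 13 4-[(tert-butyldimethylsilyl)oxy]-5-[2,6-dimethoxy-4-(2,4,6-trimethoxyphenoxy)phenoxy]-2,3-dimethoxyphenol
Product: 14 tert-butyl{6-[2,6-dimethoxy-4-(2,4,6-trimethoxyphenoxy)phenoxy]-2,3,4-trimethoxyphenoxy}dimethylsilane
Conditions: MeI, K2CO3, dry acetone, 40 °C, Ar
Reagents that add atoms: iodomethane, CI
Why: Williamson O-methylation of the unhindered phenol (flanked by hydrogen and methoxy) under anhydrous carbonate conditions that should leave the doubly flanked aryl silyl ether intact.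

Step 7
Reactants: 14 tert-butyl{6-[2,6-dimethoxy-4-(2,4,6-trimethoxyphenoxy)phenoxy]-2,3,4-trimethoxyphenoxy}dimethylsilane
Product: 15 6-[2,6-dimethoxy-4-(2,4,6-trimethoxyphenoxy)phenoxy]-2,3,4-trimethoxyphenol
Conditions: tetrabutylammonium fluoride, AcOH, THF, 0 °C
Reagents that add atoms: none
Why: Fluoride-mediated cleavage of the aryl silyl ether, driven by the Si–F bond and buffered with acetic acid so that the electron-rich phenol is released in its neutral, less oxidisable form.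

Step 8
Reactants: 16 3,4,5-trimethoxyphenol; 17 4-bromo-3,5-dimethoxybenzaldehyde
Product: 18 3,5-dimethoxy-4-(3,4,5-trimethoxyphenoxy)benzaldehyde
Conditions: CuI (10 mol%), picolinic acid (20 mol%), K3PO4, DMSO, 100 °C, Ar
Reagents that add atoms: none
Why: Ullmann-type etherification in which an unhindered electron-rich phenol meets a bromide activated by its para formyl group, which offsets the two ortho methoxy groups.

Step 9
Reactants: 18 3,5-dimethoxy-4-(3,4,5-trimethoxyphenoxy)benzaldehyde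
Product: 20 3,5-dimethoxy-4-(3,4,5-trimethoxyphenoxy)phenol, via aryl formate 19 (not isolated)
Conditions: mCPBA, CH2Cl2, 0 °C to rt; then cat. K2CO3, MeOH, rt
Reagents that add atoms: 3-chloroperoxybenzoic acid, OOC(=O)c1cccc(Cl)c1
Why: Baeyer–Villiger (Dakin-type) oxidation of an electron-rich benzaldehyde with aryl migration assisted by the para aryloxy group, followed by carbonate-catalysed methanolysis of the formate.

Step 10
Reactants: 20 3,5-dimethoxy-4-(3,4,5-trimethoxyphenoxy)phenol; 21 2-bromo-3,4,5-trimethoxybenzaldehyde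
Product: 22 2-[3,5-dimethoxy-4-(3,4,5-trimethoxyphenoxy)phenoxy]-3,4,5-trimethoxybenzaldehyde
Conditions: CuI (10 mol%), picolinic acid (20 mol%), K3PO4, DMSO, 100 °C, Ar
Reagents that add atoms: none
Why: Ullmann-type etherification of an unhindered phenol with an ortho-formyl aryl bromide, the ortho carbonyl assisting copper insertion as in classical couplings of 2-halobenzaldehydes and 2-halobenzoates.

Step 11
Reactants: 22 2-[3,5-dimethoxy-4-(3,4,5-trimethoxyphenoxy)phenoxy]-3,4,5-trimethoxybenzaldehyde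
Product: 24 2-[3,5-dimethoxy-4-(3,4,5-trimethoxyphenoxy)phenoxy]-3,4,5-trimethoxyphenol, via aryl formate 23 (not isolated)
Conditions: mCPBA, CH2Cl2, 0 °C to rt; then cat. K2CO3, MeOH, rt
Reagents that add atoms: 3-chloroperoxybenzoic acid, OOC(=O)c1cccc(Cl)c1
Why: Baeyer–Villiger (Dakin-type) oxidation in which the para methoxy and ortho aryloxy groups favour aryl over hydride migration, followed by methanolysis of the formate.

Step 12
Reactants: 24 2-[3,5-dimethoxy-4-(3,4,5-trimethoxyphenoxy)phenoxy]-3,4,5-trimethoxyphenol; 25 4-bromo-2-fluoro-6-methoxybenzaldehyde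
Product: 26 4-bromo-2-{2-[3,5-dimethoxy-4-(3,4,5-trimethoxyphenoxy)phenoxy]-3,4,5-trimethoxyphenoxy}-6-methoxybenzaldehyde
Conditions: K2CO3, DMF, 90 °C
Reagents that add atoms: none
Why: Nucleophilic aromatic substitution (addition–elimination) of the fluoride ortho to the formyl group by the phenoxide; fluoride is displaced far faster than the para bromide and no copper is present, so the bromide is kept for step 13.

Step 13
Reactants: 15 6-[2,6-dimethoxy-4-(2,4,6-trimethoxyphenoxy)phenoxy]-2,3,4-trimethoxyphenol; 26 4-bromo-2-{2-[3,5-dimethoxy-4-(3,4,5-trimethoxyphenoxy)phenoxy]-3,4,5-trimethoxyphenoxy}-6-methoxybenzaldehyde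
Product: 27 4-{6-[2,6-dimethoxy-4-(2,4,6-trimethoxyphenoxy)phenoxy]-2,3,4-trimethoxyphenoxy}-2-{2-[3,5-dimethoxy-4-(3,4,5-trimethoxyphenoxy)phenoxy]-3,4,5-trimethoxyphenoxy}-6-methoxybenzaldehyde
Conditions: CuI (20 mol%), picolinic acid (40 mol%), K3PO4, DMSO, 110 °C, Ar
Reagents that add atoms: none
Why: Ullmann-type etherification with CuI and picolinic acid, chosen for phenols flanked on both sides; the bromide carbon of 26 has no ortho substituent and is activated by the para formyl group.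

Step 14
Reactants: 27 4-{6-[2,6-dimethoxy-4-(2,4,6-trimethoxyphenoxy)phenoxy]-2,3,4-trimethoxyphenoxy}-2-{2-[3,5-dimethoxy-4-(3,4,5-trimethoxyphenoxy)phenoxy]-3,4,5-trimethoxyphenoxy}-6-methoxybenzaldehyde
Product: 29 4-{6-[2,6-dimethoxy-4-(2,4,6-trimethoxyphenoxy)phenoxy]-2,3,4-trimethoxyphenoxy}-2-{2-[3,5-dimethoxy-4-(3,4,5-trimethoxyphenoxy)phenoxy]-3,4,5-trimethoxyphenoxy}-6-methoxyphenol, via aryl formate 28 (not isolated)
Conditions: mCPBA, CH2Cl2, 0 °C to rt; then cat. K2CO3, MeOH/CH2Cl2, rt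
Reagents that add atoms: 3-chloroperoxybenzoic acid, OOC(=O)c1cccc(Cl)c1
Why: Baeyer–Villiger (Dakin-type) oxidation of a benzaldehyde flanked by methoxy and aryloxy groups and para to a third aryloxy group, all of which favour aryl migration, then methanolysis of the formate; this turns the activating formyl group into the C4 hydroxyl of ring D.

Step 15
Reactants: 29 4-{6-[2,6-dimethoxy-4-(2,4,6-trimethoxyphenoxy)phenoxy]-2,3,4-trimethoxyphenoxy}-2-{2-[3,5-dimethoxy-4-(3,4,5-trimethoxyphenoxy)phenoxy]-3,4,5-trimethoxyphenoxy}-6-methoxyphenol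
Product: 30 CNP0130704.0 (target)
Conditions: BBr3 (large excess), CH2Cl2, −78 °C to rt, Ar; then ice-water
Reagents that add atoms: none
Why: Lewis-acid cleavage of the seventeen aryl methyl ethers by BBr3 (boron coordinates the ether oxygen, bromide attacks methyl), which should leave the six diaryl ether bonds untouched because bromide cannot attack an aryl carbon; the aqueous quench releases the eighteen hydroxyls.

Compound list
1 | 2,4,6-trimethoxybenzaldehyde | COc1cc(OC)c(C=O)c(OC)c1 | starting material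
2 | 2,4,6-trimethoxyphenyl formate | COc1cc(OC)c(OC=O)c(OC)c1 | intermediate (not isolated)
3 | 2,4,6-trimethoxyphenol | COc1cc(OC)c(O)c(OC)c1 | intermediate
4 | 4-bromo-2,6-dimethoxyphenol | COc1cc(Br)cc(OC)c1O | starting material
5 | 5-bromo-2-(ethenyloxy)-1,3-dimethoxybenzene | COc1cc(Br)cc(OC)c1OC=C | intermediate
6 | 2-[4-(ethenyloxy)-3,5-dimethoxyphenoxy]-1,3,5-trimethoxybenzene (A–B vinyl ether) | C=COc1c(OC)cc(Oc2c(OC)cc(OC)cc2OC)cc1OC | intermediate
7 | dimethyl squarate (3,4-dimethoxycyclobut-3-ene-1,2-dione) | COC1=C(OC)C(=O)C1=O | starting material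
8 | {1-[2,6-dimethoxy-4-(2,4,6-trimethoxyphenoxy)phenoxy]ethenyl}lithium | [Li]C(=C)Oc1c(OC)cc(Oc2c(OC)cc(OC)cc2OC)cc1OC | intermediate (not isolated)
9 | lithium alkoxide of rac-4-hydroxy-2,3-dimethoxy-4-{1-[2,6-dimethoxy-4-(2,4,6-trimethoxyphenoxy)phenoxy]ethenyl}cyclobut-2-en-1-one (racemic) | [Li]OC1(C(=C)Oc2c(OC)cc(Oc3c(OC)cc(OC)cc3OC)cc2OC)C(OC)=C(OC)C1=O | intermediate (not isolated)
10 | rac-4-[(tert-butyldimethylsilyl)oxy]-2,3-dimethoxy-4-{1-[2,6-dimethoxy-4-(2,4,6-trimethoxyphenoxy)phenoxy]ethenyl}cyclobut-2-en-1-one (racemic) | COC1=C(OC)C(O[Si](C)(C)C(C)(C)C)(C(=C)Oc2c(OC)cc(Oc3c(OC)cc(OC)cc3OC)cc2OC)C1=O | intermediate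
11 | (3Z)-4-[(tert-butyldimethylsilyl)oxy]-5-[2,6-dimethoxy-4-(2,4,6-trimethoxyphenoxy)phenoxy]-2,3-dimethoxyhexa-1,3,5-trien-1-one (dienylketene) | O=C=C(OC)/C(OC)=C(O[Si](C)(C)C(C)(C)C)\C(=C)Oc1c(OC)cc(Oc2c(OC)cc(OC)cc2OC)cc1OC | intermediate (not isolated)
12 | 4-[(tert-butyldimethylsilyl)oxy]-5-[2,6-dimethoxy-4-(2,4,6-trimethoxyphenoxy)phenoxy]-2,3-dimethoxycyclohexa-2,4-dien-1-one | COC1=C(OC)C(O[Si](C)(C)C(C)(C)C)=C(Oc2c(OC)cc(Oc3c(OC)cc(OC)cc3OC)cc2OC)CC1=O | intermediate (not isolated)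
13 | 4-[(tert-butyldimethylsilyl)oxy]-5-[2,6-dimethoxy-4-(2,4,6-trimethoxyphenoxy)phenoxy]-2,3-dimethoxyphenol (A–B–C trimer, free OH on C3 of ring C, silyl ether on C6) | COc1c(O)cc(Oc2c(OC)cc(Oc3c(OC)cc(OC)cc3OC)cc2OC)c(O[Si](C)(C)C(C)(C)C)c1OC | intermediate
14 | tert-butyl{6-[2,6-dimethoxy-4-(2,4,6-trimethoxyphenoxy)phenoxy]-2,3,4-trimethoxyphenoxy}dimethylsilane | COc1cc(Oc2c(OC)cc(Oc3c(OC)cc(OC)cc3OC)cc2OC)c(O[Si](C)(C)C(C)(C)C)c(OC)c1OC | intermediate
15 | 6-[2,6-dimethoxy-4-(2,4,6-trimethoxyphenoxy)phenoxy]-2,3,4-trimethoxyphenol | COc1cc(Oc2c(OC)cc(Oc3c(OC)cc(OC)cc3OC)cc2OC)c(O)c(OC)c1OC | intermediate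
16 | 3,4,5-trimethoxyphenol | COc1cc(O)cc(OC)c1OC | starting material
17 | 4-bromo-3,5-dimethoxybenzaldehyde | COc1cc(C=O)cc(OC)c1Br | starting material
18 | 3,5-dimethoxy-4-(3,4,5-trimethoxyphenoxy)benzaldehyde | COc1cc(C=O)cc(OC)c1Oc1cc(OC)c(OC)c(OC)c1 | intermediate
19 | 3,5-dimethoxy-4-(3,4,5-trimethoxyphenoxy)phenyl formate | COc1cc(OC=O)cc(OC)c1Oc1cc(OC)c(OC)c(OC)c1 | intermediate (not isolated)
20 | 3,5-dimethoxy-4-(3,4,5-trimethoxyphenoxy)phenol | COc1cc(O)cc(OC)c1Oc1cc(OC)c(OC)c(OC)c1 | intermediate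
21 | 2-bromo-3,4,5-trimethoxybenzaldehyde | COc1cc(C=O)c(Br)c(OC)c1OC | starting material
22 | 2-[3,5-dimethoxy-4-(3,4,5-trimethoxyphenoxy)phenoxy]-3,4,5-trimethoxybenzaldehyde | COc1cc(C=O)c(Oc2cc(OC)c(Oc3cc(OC)c(OC)c(OC)c3)c(OC)c2)c(OC)c1OC | intermediate
23 | 2-[3,5-dimethoxy-4-(3,4,5-trimethoxyphenoxy)phenoxy]-3,4,5-trimethoxyphenyl formate | COc1cc(OC=O)c(Oc2cc(OC)c(Oc3cc(OC)c(OC)c(OC)c3)c(OC)c2)c(OC)c1OC | intermediate (not isolated)
24 | 2-[3,5-dimethoxy-4-(3,4,5-trimethoxyphenoxy)phenoxy]-3,4,5-trimethoxyphenol | COc1cc(O)c(Oc2cc(OC)c(Oc3cc(OC)c(OC)c(OC)c3)c(OC)c2)c(OC)c1OC | intermediate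
25 | 4-bromo-2-fluoro-6-methoxybenzaldehyde | COc1cc(Br)cc(F)c1C=O | starting material
26 | 4-bromo-2-{2-[3,5-dimethoxy-4-(3,4,5-trimethoxyphenoxy)phenoxy]-3,4,5-trimethoxyphenoxy}-6-methoxybenzaldehyde (D–E–F–G bromide) | COc1cc(Br)cc(Oc2cc(OC)c(OC)c(OC)c2Oc2cc(OC)c(Oc3cc(OC)c(OC)c(OC)c3)c(OC)c2)c1C=O | intermediate
27 | 4-{6-[2,6-dimethoxy-4-(2,4,6-trimethoxyphenoxy)phenoxy]-2,3,4-trimethoxyphenoxy}-2-{2-[3,5-dimethoxy-4-(3,4,5-trimethoxyphenoxy)phenoxy]-3,4,5-trimethoxyphenoxy}-6-methoxybenzaldehyde (heptamer aldehyde) | COc1cc(OC)c(Oc2cc(OC)c(Oc3cc(OC)c(OC)c(OC)c3Oc3cc(OC)c(C=O)c(Oc4cc(OC)c(OC)c(OC)c4Oc4cc(OC)c(Oc5cc(OC)c(OC)c(OC)c5)c(OC)c4)c3)c(OC)c2)c(OC)c1 | intermediate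
28 | 4-{6-[2,6-dimethoxy-4-(2,4,6-trimethoxyphenoxy)phenoxy]-2,3,4-trimethoxyphenoxy}-2-{2-[3,5-dimethoxy-4-(3,4,5-trimethoxyphenoxy)phenoxy]-3,4,5-trimethoxyphenoxy}-6-methoxyphenyl formate | COc1cc(OC)c(Oc2cc(OC)c(Oc3cc(OC)c(OC)c(OC)c3Oc3cc(OC)c(OC=O)c(Oc4cc(OC)c(OC)c(OC)c4Oc4cc(OC)c(Oc5cc(OC)c(OC)c(OC)c5)c(OC)c4)c3)c(OC)c2)c(OC)c1 | intermediate (not isolated)
29 | 4-{6-[2,6-dimethoxy-4-(2,4,6-trimethoxyphenoxy)phenoxy]-2,3,4-trimethoxyphenoxy}-2-{2-[3,5-dimethoxy-4-(3,4,5-trimethoxyphenoxy)phenoxy]-3,4,5-trimethoxyphenoxy}-6-methoxyphenol (heptamer, seventeen methyl ethers, free OH on C4 of ring D) | COc1cc(OC)c(Oc2cc(OC)c(Oc3cc(OC)c(OC)c(OC)c3Oc3cc(OC)c(O)c(Oc4cc(OC)c(OC)c(OC)c4Oc4cc(OC)c(Oc5cc(OC)c(OC)c(OC)c5)c(OC)c4)c3)c(OC)c2)c(OC)c1 | intermediate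
30 | CNP0130704.0 (heptameric phloroglucinol-derived aryl ether with eighteen free hydroxyls; achiral) | Oc1cc(O)c(Oc2cc(O)c(Oc3cc(O)c(O)c(O)c3Oc3cc(O)c(O)c(Oc4cc(O)c(O)c(O)c4Oc4cc(O)c(Oc5cc(O)c(O)c(O)c5)c(O)c4)c3)c(O)c2)c(O)c1 | target

Total step count: 15. Longest linear sequence: 9 steps (steps 1, 3, 4, 5, 6, 7, 13, 14, 15).

Steps most likely to fail

Step 4. The risk is competing deprotonation by t-BuLi at the ring C–H positions that lie between two oxygens (C3/C5 of ring A, C2/C6 of ring B), or decomposition of the α-oxygenated vinyllithium before it adds to the squarate. The fallback generates the same vinyllithium regiospecifically by tin–lithium exchange. It sets out from 6: aqueous HCl in THF should hydrolyse the vinyl ether to the phenol 2,6-dimethoxy-4-(2,4,6-trimethoxyphenoxy)phenol F1. Trichloroethylene and K2CO3 in DMF should then give the dichlorovinyl ether 2-{4-[(E)-1,2-dichloroethenyl]oxy-3,5-dimethoxyphenoxy}-1,3,5-trimethoxybenzene F2. n-BuLi (2.2 equiv, THF, −78 °C) followed by methanol should give the ynol ether 2-[4-(ethynyloxy)-3,5-dimethoxyphenoxy]-1,3,5-trimethoxybenzene F3. Hydrostannation with Bu3SnH and Pd(PPh3)4 (zerovalent palladium) is expected to place tin on the oxygen-bearing carbon, as it does for alkoxyalkynes, and give tributyl{1-[2,6-dimethoxy-4-(2,4,6-trimethoxyphenoxy)phenoxy]ethenyl}stannane F4. n-BuLi in THF at −78 °C then exchanges tin for lithium, and the fallback comes back to the route at vinyllithium 8.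

Step 5. The risk is diversion of the thermolysis: protonolysis of the enol ether by the phenol as it forms, interception of the ketene before it cyclises, or loss of the silyl group. The fallback brings ring C in ready-made instead of building it. It sets out from 6, which is hydrolysed as above to the phenol 2,6-dimethoxy-4-(2,4,6-trimethoxyphenoxy)phenol F1. Separately, Rieche formylation (Cl2CHOMe, TiCl4, CH2Cl2, 0 °C) of commercial 5-bromo-1,2,3-trimethoxybenzene should give 6-bromo-2,3,4-trimethoxybenzaldehyde F5. Ullmann coupling of F1 with F5 (CuI, picolinic acid, K3PO4, DMSO, 100 °C) should give 6-[2,6-dimethoxy-4-(2,4,6-trimethoxyphenoxy)phenoxy]-2,3,4-trimethoxybenzaldehyde F6. mCPBA followed by cat. K2CO3 in MeOH should pass through 6-[2,6-dimethoxy-4-(2,4,6-trimethoxyphenoxy)phenoxy]-2,3,4-trimethoxyphenyl formate F7, and the fallback comes back to the route at phenol 15.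

Step 13. The risk is slow C–O bond formation between a phenoxide flanked on both sides and a large bromide, so that the bromide is reduced or the phenoxide oxidised before they couple. The fallback attaches ring D alone first, as a small iodide, and adds the outer three rings afterwards. Para-iodination of commercial 2-bromo-6-methoxyphenol (N-iodosuccinimide, MeCN) should give 2-bromo-4-iodo-6-methoxyphenol F8, and methylation (MeI, K2CO3, acetone) should give 1-bromo-5-iodo-2,3-dimethoxybenzene F9. Setting out from 15, copper-catalysed coupling with excess F9 (CuI, picolinic acid, K3PO4, DMSO, 85 °C) should occur at the unhindered C–I bond and give 1-bromo-5-{6-[2,6-dimethoxy-4-(2,4,6-trimethoxyphenoxy)phenoxy]-2,3,4-trimethoxyphenoxy}-2,3-dimethoxybenzene F10. Coupling of F10 with phenol 24 under the same catalyst at 110 °C should give the octadeca-O-methyl ether of the target F11. BBr3 in CH2Cl2 then demethylates it, and the fallback comes back to the route at the target 30.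

Further compounds
F1 | step 4 | 2,6-dimethoxy-4-(2,4,6-trimethoxyphenoxy)phenol | COc1cc(Oc2c(OC)cc(OC)cc2OC)cc(OC)c1O
F2 | step 4 | 2-{4-[(E)-1,2-dichloroethenyl]oxy-3,5-dimethoxyphenoxy}-1,3,5-trimethoxybenzene | Cl/C=C(/Cl)Oc1c(OC)cc(Oc2c(OC)cc(OC)cc2OC)cc1OC
F3 | step 4 | 2-[4-(ethynyloxy)-3,5-dimethoxyphenoxy]-1,3,5-trimethoxybenzene | C#COc1c(OC)cc(Oc2c(OC)cc(OC)cc2OC)cc1OC
F4 | step 4 | tributyl{1-[2,6-dimethoxy-4-(2,4,6-trimethoxyphenoxy)phenoxy]ethenyl}stannane | C=C(Oc1c(OC)cc(Oc2c(OC)cc(OC)cc2OC)cc1OC)[Sn](CCCC)(CCCC)CCCC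
F5 | step 5 | 6-bromo-2,3,4-trimethoxybenzaldehyde | COc1cc(Br)c(C=O)c(OC)c1OC
F6 | step 5 | 6-[2,6-dimethoxy-4-(2,4,6-trimethoxyphenoxy)phenoxy]-2,3,4-trimethoxybenzaldehyde | COc1cc(Oc2c(OC)cc(Oc3c(OC)cc(OC)cc3OC)cc2OC)c(C=O)c(OC)c1OC
F7 | step 5 | 6-[2,6-dimethoxy-4-(2,4,6-trimethoxyphenoxy)phenoxy]-2,3,4-trimethoxyphenyl formate | COc1cc(Oc2c(OC)cc(Oc3c(OC)cc(OC)cc3OC)cc2OC)c(OC=O)c(OC)c1OC
F8 | step 13 | 2-bromo-4-iodo-6-methoxyphenol | COc1cc(I)cc(Br)c1O
F9 | step 13 | 1-bromo-5-iodo-2,3-dimethoxybenzene | COc1cc(I)cc(Br)c1OC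
F10 | step 13 | 1-bromo-5-{6-[2,6-dimethoxy-4-(2,4,6-trimethoxyphenoxy)phenoxy]-2,3,4-trimethoxyphenoxy}-2,3-dimethoxybenzene | COc1cc(OC)c(Oc2cc(OC)c(Oc3cc(OC)c(OC)c(OC)c3Oc3cc(OC)c(OC)c(Br)c3)c(OC)c2)c(OC)c1
F11 | step 13 | octadeca-O-methyl ether of the target | COc1cc(OC)c(Oc2cc(OC)c(Oc3cc(OC)c(OC)c(OC)c3Oc3cc(OC)c(OC)c(Oc4cc(OC)c(OC)c(OC)c4Oc4cc(OC)c(Oc5cc(OC)c(OC)c(OC)c5)c(OC)c4)c3)c(OC)c2)c(OC)c1
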